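Everything rests on opening the butenolide (ring C) at two bonds, C16–C17 and O–C19. In ring C the oxygen-bearing C16 is bonded to the alkene carbon C17, and the carbonyl C19 lies on the same side of the C17=C18 double bond as C16; an alkenylchromium reagent whose ester is already cis to the metal can therefore attack a C16 aldehyde and lactonise by itself. One ligand-controlled operation thus forms the C–C bond, the C16 stereocentre and ring C. Its precursor is the C1–C16 β,γ-unsaturated aldehyde: the sclareolide-derived decalin (rings A and B), a C13=C14 alkene of fixed geometry, and the C13 formyl group masked as a dioxolane, so that one acid hydrolysis finishes the synthesis.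

Key step: step 14

Naming: labdane numbering is used (decalin C1–C10, chain C11–C15, lactone C16–C19); Q stands for the (4aS,8aS)-2,5,5,8a-tetramethyl-3,4,4a,5,6,7,8,8a-octahydronaphthalen-1-yl group, i.e. rings A and B with the C8=C9 double bond.
Structure check: the target is 5S,10S (trans-decalin), 16R, has an E enal (CHO trans to C15) and the lactone carbonyl cis to C16 across C17=C18; the route is built to these.
Assumption: the oxazoline sulfonamide ligand OxS, (S)-N-[2-(4-isopropyl-4,5-dihydro-1,3-oxazol-2-yl)-6-methoxyphenyl]methanesulfonamide, is taken to send the alkenyl group to the Si face of the aldehyde (giving 16R); if a trial coupling shows the opposite sense, its enantiomer is used and nothing else changes.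

Step 1
Reactants: 1 (+)-sclareolide
Product: 3 methyl 2-Q-acetate, via unsaturated acid 2 (not isolated)
Conditions: H2SO4 (conc.), MeOH, rt → 50 °C
Reagents that add atoms: methanol CO
Why: Acid-mediated ionisation of the tertiary lactone C8–O bond (E1 elimination) followed by Fischer esterification should give the most substituted C8=C9 alkene under equilibrating conditions, esterification blocks relactonisation, and C5 and C10 are untouched while the C8 and C9 stereocentres of sclareolide are deliberately erased.

Step 2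
Reactants: 3 methyl 2-Q-acetate
Product: 4 2-Q-ethanol
Conditions: LiAlH4, THF, 0 °C → rt
Reagents that add atoms: none
Why: Hydride reduction of the ester to the primary alcohol; the isolated tetrasubstituted alkene is inert to LiAlH4.

Step 3
Reactants: 4 2-Q-ethanol
Product: 5 2-Q-ethyl bromide
Conditions: CBr4, PPh3, CH2Cl2, 0 °C
Reagents that add atoms: tetrabromomethane BrC(Br)(Br)Br
Why: Appel bromination, in which bromide displaces the alkoxyphosphonium group by SN2 at the primary carbon, so no cation forms that the neighbouring alkene could capture.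

Step 4
Reactants: 6 but-3-yn-1-ol
Product: 7 tert-butyl(but-3-yn-1-yloxy)dimethylsilane
Conditions: TBSCl, imidazole, CH2Cl2, 0 °C → rt
Reagents that add atoms: tert-butyldimethylsilyl chloride CC(C)(C)[Si](C)(C)Cl
Why: Standard silylation of a primary alcohol; the ether masks the future C16 oxygen through the Grignard chemistry and is later removed by fluoride without touching an acetal.

Step 5
Reactants: 7 tert-butyl(but-3-yn-1-yloxy)dimethylsilane; 8 formaldehyde (used as paraformaldehyde)
Product: 10 5-[(tert-butyldimethylsilyl)oxy]pent-2-yn-1-ol, via lithium acetylide 9 (not isolated)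
Conditions: n-BuLi, THF, −78 °C; (CH2O)n, −78 °C → rt
Reagents that add atoms: none
Why: Acetylide hydroxymethylation (deprotonation of the terminal alkyne and addition to formaldehyde) gives the 2-alkyn-1-ol whose free hydroxyl will direct the carbometalation.

Step 6
Reactants: 5 2-Q-ethyl bromide; 10 5-[(tert-butyldimethylsilyl)oxy]pent-2-yn-1-ol
Product: 14 (2E)-5-[(tert-butyldimethylsilyl)oxy]-2-(2-Q-ethyl)pent-2-en-1-ol, via homoallylic Grignard reagent 11 (not isolated), via chloromagnesium alkoxide 12 (not isolated), via alkenylmagnesium chelate 13 (not isolated)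
Conditions: 5, Mg, Et2O, reflux; 10, i-PrMgCl (0.95 equiv), THF, 0 °C; combine, CuI (10 mol%), 0 °C → rt; aq. NH4Cl
Reagents that add atoms: none
Why: Copper-catalysed anti-carbomagnesiation of a propargylic alkoxide delivers the alkyl group to C13 and places magnesium on C14 inside a five-membered chelate with the alkoxide, which forces the new C12–C13 bond and the C14–Mg bond onto opposite sides, so protonolysis with retention should leave C12 cis to C15 as one alkene isomer; prior deprotonation with a cheap Grignard reagent keeps the terpenoid reagent from being spent on the hydroxyl.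

Step 7
Reactants: 14 (2E)-5-[(tert-butyldimethylsilyl)oxy]-2-(2-Q-ethyl)pent-2-en-1-ol
Product: 15 (2E)-5-[(tert-butyldimethylsilyl)oxy]-2-(2-Q-ethyl)pent-2-enal
Conditions: MnO2 (activated), CH2Cl2, rt
Reagents that add atoms: none
Why: Chemoselective allylic oxidation with MnO2; the enal formed has CHO trans to C15, which is both the stable geometry and that of the target, so it should not drift.

Step 8
Reactants: 15 (2E)-5-[(tert-butyldimethylsilyl)oxy]-2-(2-Q-ethyl)pent-2-enal
Product: 16 tert-butyl{[(3E)-4-(1,3-dioxolan-2-yl)-6-Q-hex-3-en-1-yl]oxy}dimethylsilane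
Conditions: TMSOCH2CH2OTMS, TMSOTf (5 mol%), CH2Cl2, −78 °C; pyridine quench
Reagents that add atoms: 1,2-bis(trimethylsilyloxy)ethane C[Si](C)(C)OCCO[Si](C)(C)C
Why: Silyl-triflate-catalysed acetalisation with the bis-silyl ether of ethylene glycol is kinetically controlled at low temperature and should not move the double bond; carrying C13 at the aldehyde oxidation level removes any selective deprotection and oxidation after the key step.

Step 9
Reactants: 16 tert-butyl{[(3E)-4-(1,3-dioxolan-2-yl)-6-Q-hex-3-en-1-yl]oxy}dimethylsilane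
Product: 17 (3E)-4-(1,3-dioxolan-2-yl)-6-Q-hex-3-en-1-ol
Conditions: TBAF, THF, 0 °C → rt
Reagents that add atoms: none
Why: Fluoride-induced cleavage of the primary silyl ether; the dioxolane and both alkenes are inert to fluoride and mild base.

Step 10
Reactants: 17 (3E)-4-(1,3-dioxolan-2-yl)-6-Q-hex-3-en-1-ol
Product: 18 (3E)-4-(1,3-dioxolan-2-yl)-6-Q-hex-3-enal
Conditions: Dess–Martin periodinane, NaHCO3, CH2Cl2, 0 °C → rt; filtered, concentrated cold, used at once
Reagents that add atoms: none
Why: Dess–Martin oxidation under bicarbonate buffer is neutral and fast, which should keep the C13=C14 bond out of conjugation with the new C16 aldehyde and leave the dioxolane intact.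

Step 11
Reactants: 19 prop-2-yn-1-ol
Product: 20 tert-butyldimethyl(prop-2-yn-1-yloxy)silane
Conditions: TBSCl, imidazole, CH2Cl2, 0 °C → rt
Reagents that add atoms: tert-butyldimethylsilyl chloride CC(C)(C)[Si](C)(C)Cl
Why: Standard silylation; a silyl ether is a poor leaving group, so the later alkenylmetal at C17 should not eliminate to an allene, and it falls to the same aqueous acid that opens the dioxolane.

Step 12
Reactants: 20 tert-butyldimethyl(prop-2-yn-1-yloxy)silane
Product: 22 methyl 4-[(tert-butyldimethylsilyl)oxy]but-2-ynoate, via lithium acetylide 21 (not isolated)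
Conditions: n-BuLi, THF, −78 °C; ClCO2Me, −78 → 0 °C
Reagents that add atoms: methyl chloroformate COC(=O)Cl
Why: C-acylation of the lithium acetylide with a chloroformate gives the ynoate.

Step 13
Reactants: 22 methyl 4-[(tert-butyldimethylsilyl)oxy]but-2-ynoate
Product: 23 methyl (2Z)-4-[(tert-butyldimethylsilyl)oxy]-3-iodobut-2-enoate
Conditions: LiI, AcOH (1.5 equiv each), MeCN, 70 °C
Reagents that add atoms: lithium iodide [Li+].[I-]
Why: Hydroiodination of the ynoate by conjugate addition of iodide and protonation of the allenoate from the side away from iodine is a net anti addition that gives the Z isomer (iodine cis to the ester), and near-stoichiometric acetic acid in acetonitrile should spare the silyl ether.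

Step 14
Reactants: 18 (3E)-4-(1,3-dioxolan-2-yl)-6-Q-hex-3-enal; 23 methyl (2Z)-4-[(tert-butyldimethylsilyl)oxy]-3-iodobut-2-enoate
Product: 26 (5R)-4-{[(tert-butyldimethylsilyl)oxy]methyl}-5-[(2E)-3-(1,3-dioxolan-2-yl)-5-Q-pent-2-en-1-yl]furan-2(5H)-one, via alkenylchromium reagent 24 (not isolated), via chromium alkoxide 25 (not isolated)
Conditions: CrCl2 (10 mol%), ligand OxS (11 mol%), 1,8-bis(dimethylamino)naphthalene (11 mol%), NiCl2(2,9-dimethyl-1,10-phenanthroline) (2 mol%), Mn, ZrCp2Cl2, LiCl, MeCN, rt
Reagents that add atoms: none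
Why: Zerovalent nickel inserts into the C17–I bond of 23 with retention and passes the alkenyl group to trivalent chromium carrying the sulfonamide ligand (24), which adds to the aldehyde carbon C16 of 18 and forms the C16–C17 bond as alkoxide 25. This is the catalytic asymmetric Nozaki–Hiyama–Kishi alkenylation (Mn as terminal reductant, ZrCp2Cl2 to release chromium from oxygen), combined with the known self-lactonisation of adducts from Z-β-iodoacrylates. Ring C closes by 5-exo-trig acyl substitution: the C16 alkoxide attacks the cis ester carbonyl C19 and expels methoxide. The C16 stereocentre (R) is set by the chromium ligand alone, which directs the alkenyl group to the Si face of the unbranched aldehyde, since no substrate stereocentre is close enough to bias it. The step needs attack at one carbonyl only, retention of the Z geometry and survival of the skipped C13=C14/C16 aldehyde: the second formyl group is masked as the dioxolane, the stereoretentive nickel-to-chromium transfer and the poor leaving ability of the silyl ether keep the alkenylmetal intact, and the neutral, base-free medium keeps the alkene out of conjugation and the new C16–H from epimerising.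

Step 15
Reactants: 26 (5R)-4-{[(tert-butyldimethylsilyl)oxy]methyl}-5-[(2E)-3-(1,3-dioxolan-2-yl)-5-Q-pent-2-en-1-yl]furan-2(5H)-one
Product: 27 (2E)-4-[(2R)-3-(hydroxymethyl)-5-oxo-2,5-dihydrofuran-2-yl]-2-(2-Q-ethyl)but-2-enal (target)
Conditions: 1 M HCl (aq.), THF, 0 °C → rt
Reagents that add atoms: water O
Why: Acetal hydrolysis through the conjugated oxocarbenium ion and acid-assisted desilylation of the primary silyl ether occur together; the E enal is the stable geometry, dilute acid does not enolise C16 and the butenolide is stable to it, so no stereocentre should be disturbed.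

Compound list
1 | (+)-sclareolide, (3aR,5aS,9aS,9bR)-3a,6,6,9a-tetramethyldecahydronaphtho[2,1-b]furan-2(1H)-one | C[C@]12CCCC([C@@H]1CC[C@@]3([C@@H]2CC(=O)O3)C)(C)C | starting material
2 | 2-Q-acetic acid, 2-[(4aS,8aS)-2,5,5,8a-tetramethyl-3,4,4a,5,6,7,8,8a-octahydronaphthalen-1-yl]acetic acid | CC1=C(CC(=O)O)[C@@]2(C)CCCC(C)(C)[C@@H]2CC1 | intermediate
3 | methyl 2-Q-acetate | CC1=C(CC(=O)OC)[C@@]2(C)CCCC(C)(C)[C@@H]2CC1 | intermediate
4 | 2-Q-ethanol | CC1=C(CCO)[C@@]2(C)CCCC(C)(C)[C@@H]2CC1 | intermediate
5 | 2-Q-ethyl bromide, (4aS,8aS)-1-(2-bromoethyl)-2,5,5,8a-tetramethyl-3,4,4a,5,6,7,8,8a-octahydronaphthalene | CC1=C(CCBr)[C@@]2(C)CCCC(C)(C)[C@@H]2CC1 | intermediate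
6 | but-3-yn-1-ol | C#CCCO | starting material
7 | tert-butyl(but-3-yn-1-yloxy)dimethylsilane | C#CCCO[Si](C)(C)C(C)(C)C | intermediate
8 | formaldehyde | C=O | starting material
9 | {4-[(tert-butyldimethylsilyl)oxy]but-1-yn-1-yl}lithium | [Li]C#CCCO[Si](C)(C)C(C)(C)C | intermediate
10 | 5-[(tert-butyldimethylsilyl)oxy]pent-2-yn-1-ol | OCC#CCCO[Si](C)(C)C(C)(C)C | intermediate
11 | (2-Q-ethyl)magnesium bromide | CC1=C(CC[Mg]Br)[C@@]2(C)CCCC(C)(C)[C@@H]2CC1 | intermediate
12 | chloromagnesium 5-[(tert-butyldimethylsilyl)oxy]pent-2-yn-1-olate | Cl[Mg]OCC#CCCO[Si](C)(C)C(C)(C)C | intermediate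
13 | 3-{2-[(tert-butyldimethylsilyl)oxy]ethyl}-4-(2-Q-ethyl)-2,5-dihydro-1,2-oxamagnesole (Mg on C14, cis to the CH2O group) | CC1=C(CCC3=C(CCO[Si](C)(C)C(C)(C)C)[Mg]OC3)[C@@]2(C)CCCC(C)(C)[C@@H]2CC1 | intermediate
14 | (2E)-5-[(tert-butyldimethylsilyl)oxy]-2-(2-Q-ethyl)pent-2-en-1-ol | CC1=C(CC/C(CO)=C\CCO[Si](C)(C)C(C)(C)C)[C@@]2(C)CCCC(C)(C)[C@@H]2CC1 | intermediate
15 | (2E)-5-[(tert-butyldimethylsilyl)oxy]-2-(2-Q-ethyl)pent-2-enal | CC1=C(CC/C(C=O)=C\CCO[Si](C)(C)C(C)(C)C)[C@@]2(C)CCCC(C)(C)[C@@H]2CC1 | intermediate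
16 | tert-butyl{[(3E)-4-(1,3-dioxolan-2-yl)-6-Q-hex-3-en-1-yl]oxy}dimethylsilane | CC1=C(CC/C(C4OCCO4)=C\CCO[Si](C)(C)C(C)(C)C)[C@@]2(C)CCCC(C)(C)[C@@H]2CC1 | intermediate
17 | (3E)-4-(1,3-dioxolan-2-yl)-6-Q-hex-3-en-1-ol | CC1=C(CC/C(C4OCCO4)=C\CCO)[C@@]2(C)CCCC(C)(C)[C@@H]2CC1 | intermediate
18 | (3E)-4-(1,3-dioxolan-2-yl)-6-Q-hex-3-enal (key-step precursor) | CC1=C(CC/C(C4OCCO4)=C\CC=O)[C@@]2(C)CCCC(C)(C)[C@@H]2CC1 | intermediate
19 | prop-2-yn-1-ol | C#CCO | starting material
20 | tert-butyldimethyl(prop-2-yn-1-yloxy)silane | C#CCO[Si](C)(C)C(C)(C)C | intermediate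
21 | {3-[(tert-butyldimethylsilyl)oxy]prop-1-yn-1-yl}lithium | [Li]C#CCO[Si](C)(C)C(C)(C)C | intermediate
22 | methyl 4-[(tert-butyldimethylsilyl)oxy]but-2-ynoate | COC(=O)C#CCO[Si](C)(C)C(C)(C)C | intermediate
23 | methyl (2Z)-4-[(tert-butyldimethylsilyl)oxy]-3-iodobut-2-enoate | COC(=O)/C=C(\I)CO[Si](C)(C)C(C)(C)C | intermediate
24 | methyl (2Z)-4-[(tert-butyldimethylsilyl)oxy]-3-(dichlorochromio)but-2-enoate (trivalent chromium, chiral ligand not drawn) | COC(=O)/C=C(\[Cr](Cl)Cl)CO[Si](C)(C)C(C)(C)C | intermediate
25 | dichlorochromium alkoxide of methyl (2Z,4R,6E)-3-{[(tert-butyldimethylsilyl)oxy]methyl}-7-(1,3-dioxolan-2-yl)-4-hydroxy-9-Q-nona-2,6-dienoate (ligand not drawn) | CC1=C(CC/C(C4OCCO4)=C\C[C@@H](O[Cr](Cl)Cl)/C(CO[Si](C)(C)C(C)(C)C)=C\C(=O)OC)[C@@]2(C)CCCC(C)(C)[C@@H]2CC1 | intermediate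
26 | (5R)-4-{[(tert-butyldimethylsilyl)oxy]methyl}-5-[(2E)-3-(1,3-dioxolan-2-yl)-5-Q-pent-2-en-1-yl]furan-2(5H)-one (key-step product) | CC1=C(CC/C(C4OCCO4)=C\C[C@H]3OC(=O)C=C3CO[Si](C)(C)C(C)(C)C)[C@@]2(C)CCCC(C)(C)[C@@H]2CC1 | intermediate
27 | (2E)-4-[(2R)-3-(hydroxymethyl)-5-oxo-2,5-dihydrofuran-2-yl]-2-(2-Q-ethyl)but-2-enal | CC1=C(CC/C(C=O)=C\C[C@H]2OC(=O)C=C2CO)[C@@]2(C)CCCC(C)(C)[C@@H]2CC1 | target

Total step count: 15. Longest linear sequence: 10 steps (1, 2, 3, 6, 7, 8, 9, 10, 14, 15).

Steps most likely to fail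

1. Step 14. Facial discrimination at an unbranched aldehyde by the chromium ligand may be incomplete, chromium turnover may stall, or the aldehyde may drift into conjugation during a slow coupling. The fallback sets out from 18 and comes back to the route at 27. Aldehyde 18 would be alkynylated with methyl propiolate under ZnMe2 and a ProPhenol ligand (antipode chosen for the 4R carbinol; Ph3PO, toluene, 0 °C), a catalytic asymmetric alkynylzinc addition, to give methyl (4R,6E)-7-(1,3-dioxolan-2-yl)-4-hydroxy-9-Q-non-6-en-2-ynoate F1. Syn addition of the cuprate LiCu[CH2OCH(CH3)OEt]2 (from tributyl[(1-ethoxyethoxy)methyl]stannane, n-BuLi and CuBr·SMe2; THF, −78 °C) would place the protected hydroxymethyl group on C17 cis to H18, which leaves the ester cis to the C16 oxygen. The hydroxy ester should therefore lactonise on work-up to (5R)-5-[(2E)-3-(1,3-dioxolan-2-yl)-5-Q-pent-2-en-1-yl]-4-[(1-ethoxyethoxy)methyl]furan-2(5H)-one F2. The aqueous acid of step 15 would then remove the ethoxyethyl acetal and the dioxolane together to give 27. The stereocentre here comes from a zinc catalyst of a different class and the ring from a conjugate addition, so a weakness of the chromium system is not inherited.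

2. Step 6. The copper-catalysed addition may stall on the internal alkyne, the Grignard reagent may be lost to protonolysis or homocoupling before it adds, or some addition of the wrong sense may erode the alkene geometry. The fallback sets out from 5 and comes back at 14. Bromide 5 would alkylate trimethyl phosphonoacetate (NaH, DMF, 50 °C) to give methyl 2-(dimethoxyphosphoryl)-4-Q-butanoate F3. Horner–Wadsworth–Emmons olefination of F3 with 3-[(tert-butyldimethylsilyl)oxy]propanal (NaH, THF, 0 °C) should give mainly methyl (2E)-5-[(tert-butyldimethylsilyl)oxy]-2-(2-Q-ethyl)pent-2-enoate F4, with the ester trans to C15 as in 14; the minor geometric isomer would be removed by chromatography. Reduction with i-Bu2AlH (CH2Cl2, −78 °C) would give 14.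

3. Step 1. The cationic dehydration may leave trisubstituted and exocyclic alkene isomers that are hard to separate, relactonise to the C8-epimeric lactone, or trigger a methyl shift. The fallback sets out from 1 and comes back at 3. Saponification (KOH, MeOH/H2O, reflux) would give potassium 2-[(1R,2R,4aS,8aS)-2-hydroxy-2,5,5,8a-tetramethyldecahydronaphthalen-1-yl]acetate F5, which would be methylated without acidification (MeI, DMF) to methyl 2-[(1R,2R,4aS,8aS)-2-hydroxy-2,5,5,8a-tetramethyldecahydronaphthalen-1-yl]acetate F6. Dehydration through the chlorosulfite (SOCl2, pyridine, CH2Cl2, −78 °C), which avoids a free cation, should give mainly the exocyclic alkene methyl 2-[(1S,4aS,8aS)-5,5,8a-trimethyl-2-methylidenedecahydronaphthalen-1-yl]acetate F7. Iodine-catalysed equilibration (I2, toluene, 80 °C) would then move the double bond to the tetrasubstituted C8=C9 position and give 3.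

Further compounds
F1 | step 14 | methyl (4R,6E)-7-(1,3-dioxolan-2-yl)-4-hydroxy-9-Q-non-6-en-2-ynoate | CC1=C(CC/C(C4OCCO4)=C\C[C@@H](O)C#CC(=O)OC)[C@@]2(C)CCCC(C)(C)[C@@H]2CC1
F2 | step 14 | (5R)-5-[(2E)-3-(1,3-dioxolan-2-yl)-5-Q-pent-2-en-1-yl]-4-[(1-ethoxyethoxy)methyl]furan-2(5H)-one (both epimers at the ethoxyethyl carbon) | CC1=C(CC/C(C4OCCO4)=C\C[C@H]3OC(=O)C=C3COC(C)OCC)[C@@]2(C)CCCC(C)(C)[C@@H]2CC1
F3 | step 6 | methyl 2-(dimethoxyphosphoryl)-4-Q-butanoate (both C2 epimers) | CC1=C(CCC(C(=O)OC)P(=O)(OC)OC)[C@@]2(C)CCCC(C)(C)[C@@H]2CC1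
F4 | step 6 | methyl (2E)-5-[(tert-butyldimethylsilyl)oxy]-2-(2-Q-ethyl)pent-2-enoate | CC1=C(CC/C(C(=O)OC)=C\CCO[Si](C)(C)C(C)(C)C)[C@@]2(C)CCCC(C)(C)[C@@H]2CC1
F5 | step 1 | potassium 2-[(1R,2R,4aS,8aS)-2-hydroxy-2,5,5,8a-tetramethyldecahydronaphthalen-1-yl]acetate | C[C@]12CCCC(C)(C)[C@@H]1CC[C@@](O)([C@@H]2CC(=O)[O-])C.[K+]
F6 | step 1 | methyl 2-[(1R,2R,4aS,8aS)-2-hydroxy-2,5,5,8a-tetramethyldecahydronaphthalen-1-yl]acetate | C[C@]12CCCC(C)(C)[C@@H]1CC[C@@](O)([C@@H]2CC(=O)OC)C
F7 | step 1 | methyl 2-[(1S,4aS,8aS)-5,5,8a-trimethyl-2-methylidenedecahydronaphthalen-1-yl]acetate | C[C@]12CCCC(C)(C)[C@@H]1CCC(=C)[C@@H]2CC(=O)OC
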